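**Assumption:** atom labels C1–C15 follow germacrane numbering of the target (C1/C10 epoxide, C3 carbinol, C4=C5, C6 lactone carbinol, C7, C8 ester carbinol, C11–C13 methylene lactone, C14 = CH2OH, C15 = CH3). The target is read as 1β,10α-epoxy-3β,14-dihydroxy-8β-[(2S)-2-methylbutanoyloxy]-4Z-germacra-4,11(13)-dien-12,6α-olide. TBS = tert-butyldimethylsilyl, TES = triethylsilyl.

## Retrosynthetic overview

1. Target ⇐ desilylation and C8 acylation of a macrocyclic 8β-alcohol.
2. Macrocycle ⇐ C7–C8 bond: SmI2 ketyl-radical 10-exo cyclisation of a C8 aldehyde onto a 3-(acetoxymethyl)butenolide; the enolate then loses acetate to give the α-methylene lactone (sets C7 and C8).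
3. Seco aldehyde ⇐ C3–C4 bond: asymmetric Nozaki–Hiyama–Kishi coupling of a Z-vinyl iodide butenolide (fragment A) with an epoxy aldehyde (fragment B).
4. Fragment A ⇐ ring-closing metathesis, Red-Al/iodine, kinetic resolution, acrolein + propynyl Grignard. Fragment B ⇐ ozonolysis, Sharpless epoxidation, carbomagnesiation of propargyl alcohol.
5. Ring order: butenolide (metathesis), epoxide (Sharpless), ten-membered carbocycle last (radical).

## Route

Step 1
Reactants: 1 1-propynylmagnesium bromide; 2 acrolein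
Product: 3 (±)-hex-1-en-4-yn-3-ol
Conditions: THF, −78 °C to 0 °C; H2O
Reagents that add atoms: none
Why: 1,2-addition of the alkynyl Grignard reagent to the aldehyde gives the racemic carbinol that becomes C6 (Grignard addition).

Step 2
Reactants: 3 (±)-hex-1-en-4-yn-3-ol
Product: 4 (S)-hex-1-en-4-yn-3-ol
Conditions: Ti(OiPr)4, L-(+)-diisopropyl tartrate, t-BuOOH (0.6 equiv), 4 Å MS, CH2Cl2, −20 °C
Reagents that add atoms: none
Why: Sharpless kinetic resolution, in which the R enantiomer is epoxidised at its vinyl group much faster with the L-(+)-tartrate so that the S alcohol needed for C6 is recovered in high ee at about 60 % conversion.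

Step 3
Reactants: 4 (S)-hex-1-en-4-yn-3-ol
Product: 6 (3S,4Z)-5-iodohexa-1,4-dien-3-ol, via cyclic sodium alkenylalanate 5 (not isolated)
Conditions: NaAlH2(OCH2CH2OMe)2 (Red-Al), THF, 0 °C; then I2, −78 °C
Reagents that add atoms: iodine, II
Why: Alkoxide-directed trans-hydroalumination of the propargylic alkyne puts H on C5 and Al on C4 inside a five-membered ring, and iodinolysis with retention gives the vinyl iodide with iodine cis to C6, which fixes the 4Z geometry (Red-Al/iodine reduction–iodination).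

Step 4
Reactants: 7 2-(bromomethyl)acrylic acid
Product: 8 2-(acetoxymethyl)acrylic acid
Conditions: KOAc (3 equiv), AcOH, 70 °C
Reagents that add atoms: potassium acetate, CC(=O)[O-].[K+]
Why: Displacement of the allylic bromide by acetate (SN2 and SN2′ give the same product) installs the group that later leaves from the samarium enolate (nucleophilic substitution).

Step 5
Reactants: 6 (3S,4Z)-5-iodohexa-1,4-dien-3-ol; 8 2-(acetoxymethyl)acrylic acid
Product: 9 (3S,4Z)-5-iodohexa-1,4-dien-3-yl 2-(acetoxymethyl)acrylate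
Conditions: DCC, DMAP (5 mol %), CH2Cl2, 0 °C
Reagents that add atoms: none
Why: Steglich esterification of the secondary alcohol, which does not touch the C6 stereocentre.

Step 6
Reactants: 9 (3S,4Z)-5-iodohexa-1,4-dien-3-yl 2-(acetoxymethyl)acrylate
Product: 10 [(5S)-5-[(1Z)-2-iodoprop-1-en-1-yl]-2-oxo-2,5-dihydrofuran-3-yl]methyl acetate (fragment A)
Conditions: second-generation Grubbs catalyst RuCl2(H2IMes)(PCy3)(=CHPh) (5 mol %), toluene (5 mM), 80 °C
Reagents that add atoms: none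
Why: Ring-closing metathesis joins the terminal vinyl group and the 1,1-disubstituted acrylate into the butenolide, while the trisubstituted iodoalkene is inert.

Step 7
Reactants: 11 prop-2-yn-1-ol; 12 allylmagnesium bromide; 13 1-bromo-3-methylbut-2-ene
Product: 15 (2Z)-6-methyl-2-(prop-2-en-1-yl)hepta-2,5-dien-1-ol, via alkenylmagnesium bromide 14 (not isolated)
Conditions: 12 (2.1 equiv), CuI (10 mol %), Et2O, 0 °C to rt; then 13, THF, −20 °C to rt; H2O
Reagents that add atoms: none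
Why: Copper-catalysed anti carbomagnesiation of propargyl alcohol (Duboudin reaction) puts the allyl group on C10 and magnesium on C1 cis to the CH2O group, and copper-mediated SN2 coupling with prenyl bromide with retention gives the alkene with C14 cis to C2.

Step 8
Reactants: 15 (2Z)-6-methyl-2-(prop-2-en-1-yl)hepta-2,5-dien-1-ol
Product: 16 [(2S,3R)-3-(3-methylbut-2-en-1-yl)-2-(prop-2-en-1-yl)oxiran-2-yl]methanol
Conditions: Ti(OiPr)4 (10 mol %), L-(+)-diethyl tartrate (12 mol %), t-BuOOH, 4 Å MS, CH2Cl2, −20 °C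
Reagents that add atoms: tert-butyl hydroperoxide, CC(C)(C)OO
Why: Sharpless asymmetric epoxidation touches only the allylic-alcohol alkene, and the L-(+)-tartrate delivers oxygen to the face that gives the C1 (R), C10 (S) epoxide (reagent control).

Step 9
Reactants: 16 [(2S,3R)-3-(3-methylbut-2-en-1-yl)-2-(prop-2-en-1-yl)oxiran-2-yl]methanol
Product: 17 tert-butyl{[(2S,3R)-3-(3-methylbut-2-en-1-yl)-2-(prop-2-en-1-yl)oxiran-2-yl]methoxy}dimethylsilane
Conditions: TBSCl, imidazole, CH2Cl2, 0 °C to rt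
Reagents that add atoms: tert-butyldimethylsilyl chloride, CC(C)(C)[Si](C)(C)Cl
Why: Routine silylation of the primary C14 alcohol (protection).

Step 10
Reactants: 17 tert-butyl{[(2S,3R)-3-(3-methylbut-2-en-1-yl)-2-(prop-2-en-1-yl)oxiran-2-yl]methoxy}dimethylsilane
Product: 19 2-[(2R,3S)-3-(TBSO-methyl)-3-(prop-2-en-1-yl)oxiran-2-yl]acetaldehyde (fragment B), via ozonide 18 (not isolated)
Conditions: O3 (1.0 equiv, Sudan Red 7B end point), CH2Cl2, −78 °C; then PPh3, −78 °C to rt
Reagents that add atoms: ozone, [O-][O+]=O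
Why: Ozone attacks the electron-rich trisubstituted prenyl alkene far faster than the monosubstituted allyl alkene, so titrated ozonolysis unveils only the C3 aldehyde (chemoselective ozonolysis).

Step 11
Reactants: 10 [(5S)-5-[(1Z)-2-iodoprop-1-en-1-yl]-2-oxo-2,5-dihydrofuran-3-yl]methyl acetate; 19 2-[(2R,3S)-3-(TBSO-methyl)-3-(prop-2-en-1-yl)oxiran-2-yl]acetaldehyde
Product: 20 [(5R)-5-{(1Z,3S)-3-hydroxy-2-methyl-4-[(2R,3S)-3-(TBSO-methyl)-3-(prop-2-en-1-yl)oxiran-2-yl]but-1-en-1-yl}-2-oxo-2,5-dihydrofuran-3-yl]methyl acetate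
Conditions: CrCl2 (4 equiv), (R)-N-[2-(4-isopropyl-4,5-dihydrooxazol-2-yl)-6-methylphenyl]methanesulfonamide (4.4 equiv), Et3N (4.4 equiv, pre-complexed), NiCl2 (2 mol %), THF, rt
Reagents that add atoms: none
Why: Asymmetric Nozaki–Hiyama–Kishi coupling joins C4 to C3 with retention of the Z geometry, the chiral sulfonamide–chromium complex is relied on to set the C3 carbinol as 3S (the ligand enantiomer is assigned by analogy and must be confirmed on the first run), and lactone, acetate, epoxide and silyl ether are tolerated.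

Step 12
Reactants: 20 the C3 alcohol from step 11
Product: 21 [(5R)-5-{(1Z,3S)-3-(TBSO)-2-methyl-4-[(2R,3S)-3-(TBSO-methyl)-3-(prop-2-en-1-yl)oxiran-2-yl]but-1-en-1-yl}-2-oxo-2,5-dihydrofuran-3-yl]methyl acetate
Conditions: TBSOTf, 2,6-lutidine, CH2Cl2, −78 °C
Reagents that add atoms: tert-butyldimethylsilyl triflate, CC(C)(C)[Si](C)(C)OS(=O)(=O)C(F)(F)F
Why: Silylation of the hindered secondary allylic alcohol with the silyl triflate and a hindered weak base that leaves the butenolide alone (protection).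

Step 13
Reactants: 21 the bis-TBS ether from step 12
Product: 23 [(5R)-5-{(1Z,3S)-3-(TBSO)-2-methyl-4-[(2R,3S)-3-(TBSO-methyl)-3-(2-oxoethyl)oxiran-2-yl]but-1-en-1-yl}-2-oxo-2,5-dihydrofuran-3-yl]methyl acetate, via diol 22 (not isolated)
Conditions: K2OsO4·2H2O (2 mol %), NaIO4 (4 equiv), 2,6-lutidine, dioxane–H2O (3:1), 0 °C to rt
Reagents that add atoms: sodium periodate, [Na+].[O-]I(=O)(=O)=O
Why: Lemieux–Johnson cleavage, in which osmylation prefers the unhindered monosubstituted alkene over the hindered C4=C5 alkene (deactivated by two allylic oxygens) and the conjugated butenolide alkene, and periodate then cleaves the diol to the C8 aldehyde.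

Step 14
Reactants: 23 the seco aldehyde from step 13
Product: 27 (1R,3S,4Z,6R,7R,8R,10S)-1,10-epoxy-8-hydroxy-3,14-bis(TBSO)germacra-4,11(13)-dien-12,6-olide, via samarium ketyl radical 24 (not isolated), via lactone α-radical 25 (not isolated), via samarium enolate 26 (not isolated)
Conditions: SmI2 (2.5 equiv, 0.1 M in THF), 23 added by syringe pump (final 2 mM), THF, −78 °C to −20 °C; aq. NH4Cl
Reagents that add atoms: none
Why: Proposed new method: SmI2 reduces the aldehyde to ketyl radical 24, which closes the ten-membered ring by 10-exo-trig addition to C7 of the butenolide (trans ring fusion is expected because the cis mode needs a near-eclipsed C5–C6–C7–C8 torsion, and the 8β-oxygen is expected from a transition state with the samarium-bound ketyl oxygen gauche to C11 and the C9 chain anti to it), after which radical 25 is reduced to trivalent samarium enolate 26 that expels acetate to give the α-methylene lactone; the closest known chemistry is the SmI2 ketyl–olefin (ketyl–enoate) cyclisation and the β-elimination of β-acetoxy samarium enolates, the ring size being the untested element.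

Step 15
Reactants: 27 the macrocyclic 8β-alcohol from step 14; 28 (S)-2-methylbutanoic acid
Product: 29 (1R,3S,4Z,6R,7R,8R,10S)-1,10-epoxy-8-[(2S)-2-methylbutanoyloxy]-3,14-bis(TBSO)germacra-4,11(13)-dien-12,6-olide
Conditions: DIC, DMAP (10 mol %), CH2Cl2, 0 °C
Reagents that add atoms: none
Why: Steglich esterification of the only free hydroxyl proceeds with retention at C8 and at the α-carbon of the acid.

Step 16
Reactants: 29 the bis-TBS ester from step 15
Product: 30 (1R,3S,4Z,6R,7R,8R,10S)-1,10-epoxy-3,14-dihydroxy-8-[(2S)-2-methylbutanoyloxy]germacra-4,11(13)-dien-12,6-olide (CNP0356520.3)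
Conditions: HF·pyridine, pyridine, THF, 0 °C to rt
Reagents that add atoms: none
Why: Buffered fluoride cleavage of both silyl ethers leaves the epoxide, the ester and the α-methylene lactone intact (global desilylation).

## Compound list

1 | 1-propynylmagnesium bromide | CC#C[Mg]Br | starting material
2 | acrolein | C=CC=O | starting material
3 | (±)-hex-1-en-4-yn-3-ol | C=CC(O)C#CC | intermediate
4 | (S)-hex-1-en-4-yn-3-ol | C=C[C@H](O)C#CC | intermediate
5 | sodium (5S)-2,2-bis(2-methoxyethoxy)-3-methyl-5-vinyl-2,5-dihydro-1,2-oxaluminol-2-uide (cyclic alkenylalanate, Al on C4 cis to C6) | C=C[C@@H]1O[Al-](OCCOC)(OCCOC)C(C)=C1.[Na+] | intermediate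
6 | (3S,4Z)-5-iodohexa-1,4-dien-3-ol | C=C[C@H](O)/C=C(/C)I | intermediate
7 | 2-(bromomethyl)acrylic acid | C=C(CBr)C(=O)O | starting material
8 | 2-(acetoxymethyl)acrylic acid | CC(=O)OCC(=C)C(=O)O | intermediate
9 | (3S,4Z)-5-iodohexa-1,4-dien-3-yl 2-(acetoxymethyl)acrylate | C=C[C@H](OC(=O)C(=C)COC(C)=O)/C=C(/C)I | intermediate
10 | [(5S)-5-[(1Z)-2-iodoprop-1-en-1-yl]-2-oxo-2,5-dihydrofuran-3-yl]methyl acetate (fragment A) | CC(=O)OCC1=C[C@H](OC1=O)/C=C(/C)I | intermediate
11 | prop-2-yn-1-ol | C#CCO | starting material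
12 | allylmagnesium bromide | C=CC[Mg]Br | starting material
13 | 1-bromo-3-methylbut-2-ene (prenyl bromide) | CC(C)=CCBr | starting material
14 | bromomagnesium (2Z)-2-allyl-3-(bromomagnesio)prop-2-en-1-olate (Mg on C1 cis to CH2O) | Br[Mg]/C=C(/CC=C)CO[Mg]Br | intermediate
15 | (2Z)-6-methyl-2-(prop-2-en-1-yl)hepta-2,5-dien-1-ol | OC/C(CC=C)=C\CC=C(C)C | intermediate
16 | [(2S,3R)-3-(3-methylbut-2-en-1-yl)-2-(prop-2-en-1-yl)oxiran-2-yl]methanol | CC(C)=CC[C@H]1O[C@]1(CO)CC=C | intermediate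
17 | tert-butyl{[(2S,3R)-3-(3-methylbut-2-en-1-yl)-2-(prop-2-en-1-yl)oxiran-2-yl]methoxy}dimethylsilane | CC(C)=CC[C@H]1O[C@]1(CO[Si](C)(C)C(C)(C)C)CC=C | intermediate
18 | 3,3-dimethyl-1,2,4-trioxolane (ozonide) formed at the prenyl alkene of 17, epimeric at the new acetal carbon | CC1(C)OOC(C[C@H]2O[C@]2(CO[Si](C)(C)C(C)(C)C)CC=C)O1 | intermediate
19 | 2-[(2R,3S)-3-({[tert-butyl(dimethyl)silyl]oxy}methyl)-3-(prop-2-en-1-yl)oxiran-2-yl]acetaldehyde (fragment B) | O=CC[C@H]1O[C@]1(CO[Si](C)(C)C(C)(C)C)CC=C | intermediate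
20 | [(5R)-5-{(1Z,3S)-3-hydroxy-2-methyl-4-[(2R,3S)-3-(TBSO-methyl)-3-(prop-2-en-1-yl)oxiran-2-yl]but-1-en-1-yl}-2-oxo-2,5-dihydrofuran-3-yl]methyl acetate | CC(=O)OCC1=C[C@H](OC1=O)/C=C(/C)[C@@H](O)C[C@H]2O[C@]2(CO[Si](C)(C)C(C)(C)C)CC=C | intermediate
21 | C3 TBS ether of 20 | CC(=O)OCC1=C[C@H](OC1=O)/C=C(/C)[C@@H](O[Si](C)(C)C(C)(C)C)C[C@H]2O[C@]2(CO[Si](C)(C)C(C)(C)C)CC=C | intermediate
22 | 2,3-dihydroxypropyl analogue of 21 (diol at the former allyl group, both C8 epimers) | CC(=O)OCC1=C[C@H](OC1=O)/C=C(/C)[C@@H](O[Si](C)(C)C(C)(C)C)C[C@H]2O[C@]2(CO[Si](C)(C)C(C)(C)C)CC(O)CO | intermediate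
23 | [(5R)-5-{(1Z,3S)-3-(TBSO)-2-methyl-4-[(2R,3S)-3-(TBSO-methyl)-3-(2-oxoethyl)oxiran-2-yl]but-1-en-1-yl}-2-oxo-2,5-dihydrofuran-3-yl]methyl acetate (seco aldehyde) | CC(=O)OCC1=C[C@H](OC1=O)/C=C(/C)[C@@H](O[Si](C)(C)C(C)(C)C)C[C@H]2O[C@]2(CO[Si](C)(C)C(C)(C)C)CC=O | intermediate
24 | C8 ketyl radical of 23 bound to trivalent samarium (O–SmI2) | CC(=O)OCC1=C[C@H](OC1=O)/C=C(/C)[C@@H](O[Si](C)(C)C(C)(C)C)C[C@H]2O[C@]2(CO[Si](C)(C)C(C)(C)C)C[CH]O[Sm](I)I | intermediate
25 | cyclised C11 radical (ten-membered ring closed, C8–O–SmI2, CH2OAc still on C11) | CC(=O)OC[C]1C(=O)O[C@@H]2/C=C(/C)[C@@H](O[Si](C)(C)C(C)(C)C)C[C@H]3O[C@]3(CO[Si](C)(C)C(C)(C)C)C[C@@H](O[Sm](I)I)[C@@H]12 | intermediate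
26 | trivalent samarium lactone enolate of 25 (C11=C12–O–SmI2) | CC(=O)OCC1=C(O[Sm](I)I)O[C@@H]2/C=C(/C)[C@@H](O[Si](C)(C)C(C)(C)C)C[C@H]3O[C@]3(CO[Si](C)(C)C(C)(C)C)C[C@@H](O[Sm](I)I)[C@@H]12 | intermediate
27 | (1R,3S,4Z,6R,7R,8R,10S)-1,10-epoxy-8-hydroxy-3,14-bis(TBSO)germacra-4,11(13)-dien-12,6-olide (1β,10α-epoxide, 3β-OTBS, 8β-OH, trans-fused lactone) | C=C1C(=O)O[C@@H]2/C=C(/C)[C@@H](O[Si](C)(C)C(C)(C)C)C[C@H]3O[C@]3(CO[Si](C)(C)C(C)(C)C)C[C@@H](O)[C@@H]12 | intermediate
28 | (S)-2-methylbutanoic acid | CC[C@H](C)C(=O)O | starting material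
29 | 8-O-[(2S)-2-methylbutanoyl] ester of 27 | C=C1C(=O)O[C@@H]2/C=C(/C)[C@@H](O[Si](C)(C)C(C)(C)C)C[C@H]3O[C@]3(CO[Si](C)(C)C(C)(C)C)C[C@@H](OC(=O)[C@@H](C)CC)[C@@H]12 | intermediate
30 | (1R,3S,4Z,6R,7R,8R,10S)-1,10-epoxy-3,14-dihydroxy-8-[(2S)-2-methylbutanoyloxy]germacra-4,11(13)-dien-12,6-olide | C=C1C(=O)O[C@@H]2/C=C(/C)[C@@H](O)C[C@H]3O[C@]3(CO)C[C@@H](OC(=O)[C@@H](C)CC)[C@@H]12 | target

## Step count and risks

Total steps: 16. Longest linear sequence: 11 (steps 1, 2, 3, 5, 6, 11, 12, 13, 14, 15, 16); step 4 and steps 7–10 are branches.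

**Step 14 (radical macrocyclisation).** Ten-membered rings are the hardest size for radical ring closure. The configurations at C7 and C8 rest on transition-state arguments, and the acetoxymethyl butenolide could be reduced before the aldehyde. The fallback keeps a radical C7–C8 bond formation but uses an acyl radical. It sets out from 23: Pinnick oxidation (NaClO2, NaH2PO4, 2-methyl-2-butene) gives the C8 carboxylic acid F1, and PhSeSePh/PBu3 converts it into the Se-phenyl selenoester F2. Slow addition of (TMS)3SiH/AIBN in benzene at 80 °C generates the acyl radical, which closes onto C7 to give the macrocyclic C8 ketone F3 (C11–H, CH2OAc retained). Reduction with NaBH4/CeCl3·7H2O at −78 °C gives the 8-hydroxy lactone F4, and DBU at 0 °C eliminates acetic acid to return to the route at 27.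

**Step 11 (C3 configuration in the fragment coupling).** The epoxide gives little substrate bias and its weak 1,3-preference opposes the required 1,3-syn relationship, so the outcome depends wholly on the chiral chromium complex. The fallback sets out from 10 and 19: an unligated coupling (CrCl2, catalytic NiCl2, DMSO) gives the C3-epimeric alcohol mixture F5, and Dess–Martin periodinane oxidises it to the Z-enone F6. Reduction with (R)-2-methyl-CBS-oxazaborolidine and catecholborane at −78 °C, with the alkenyl group acting as the large substituent, gives the 3S alcohol and returns to the route at 20.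

**Step 13 (chemoselective alkene cleavage).** Osmylation could also attack C4=C5, and the β,γ-epoxy aldehyde product is fragile. The fallback moves the osmylation to the fragment stage, where the allyl group is the only alkene. It sets out from 19: OsO4 (cat.)/NMO gives the diol aldehyde F7, and TESOTf/2,6-lutidine gives the bis-TES ether F8. Coupling with 10 as in step 11 gives the allylic alcohol F9, and TBSOTf gives the TBS ether F10. PPTS in MeOH at 0 °C removes only the two TES groups and returns to the route at 22, which NaIO4 alone cleaves to 23.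

## Further compounds

F1 | step 14 | C8 carboxylic acid from 23 | CC(=O)OCC1=C[C@H](OC1=O)/C=C(/C)[C@@H](O[Si](C)(C)C(C)(C)C)C[C@H]2O[C@]2(CO[Si](C)(C)C(C)(C)C)CC(=O)O
F2 | step 14 | Se-phenyl selenoester of F1 | CC(=O)OCC1=C[C@H](OC1=O)/C=C(/C)[C@@H](O[Si](C)(C)C(C)(C)C)C[C@H]2O[C@]2(CO[Si](C)(C)C(C)(C)C)CC(=O)[Se]c1ccccc1
F3 | step 14 | macrocyclic C8 ketone with saturated 11-(acetoxymethyl) lactone (C11 epimers) | CC(=O)OCC1C(=O)O[C@@H]2/C=C(/C)[C@@H](O[Si](C)(C)C(C)(C)C)C[C@H]3O[C@]3(CO[Si](C)(C)C(C)(C)C)CC(=O)[C@@H]12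
F4 | step 14 | 8β-hydroxy analogue of F3 | CC(=O)OCC1C(=O)O[C@@H]2/C=C(/C)[C@@H](O[Si](C)(C)C(C)(C)C)C[C@H]3O[C@]3(CO[Si](C)(C)C(C)(C)C)C[C@@H](O)[C@@H]12
F5 | step 11 | C3-epimeric mixture of alcohol 20 | CC(=O)OCC1=C[C@H](OC1=O)/C=C(/C)C(O)C[C@H]2O[C@]2(CO[Si](C)(C)C(C)(C)C)CC=C
F6 | step 11 | C3 ketone (Z-enone) from F5 | CC(=O)OCC1=C[C@H](OC1=O)/C=C(/C)C(=O)C[C@H]2O[C@]2(CO[Si](C)(C)C(C)(C)C)CC=C
F7 | step 13 | 2-[(2R,3S)-3-(TBSO-methyl)-3-(2,3-dihydroxypropyl)oxiran-2-yl]acetaldehyde | O=CC[C@H]1O[C@]1(CO[Si](C)(C)C(C)(C)C)CC(O)CO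
F8 | step 13 | bis-TES ether of F7 | O=CC[C@H]1O[C@]1(CO[Si](C)(C)C(C)(C)C)CC(O[Si](CC)(CC)CC)CO[Si](CC)(CC)CC
F9 | step 13 | coupling product of 10 and F8 (3S alcohol) | CC(=O)OCC1=C[C@H](OC1=O)/C=C(/C)[C@@H](O)C[C@H]2O[C@]2(CO[Si](C)(C)C(C)(C)C)CC(O[Si](CC)(CC)CC)CO[Si](CC)(CC)CC
F10 | step 13 | C3 TBS ether of F9 | CC(=O)OCC1=C[C@H](OC1=O)/C=C(/C)[C@@H](O[Si](C)(C)C(C)(C)C)C[C@H]2O[C@]2(CO[Si](C)(C)C(C)(C)C)CC(O[Si](CC)(CC)CC)CO[Si](CC)(CC)CC
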